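- The 34.3% of starting material left at 15.0 min in the ash run was where I began: if its loss was first order in the fraction still there, that leftover meant a rate constant of 0.0713 /min, and I took 9.72 min as the clock, the time in which the unturned fraction halves at 50 °C.

| flask | starting material | first nucleophile | second nucleophile | temperature | remark | time |
|---|---|---|---|---|---|---|
| ash | 0.50 M | 0.35 M | 0.90 M | 50 °C | run made earlier |  |
| cedar | 0.50 M | 0.35 M | 1.8 M | 50 °C | run made earlier |  |
| summer | 0.50 M (fed, over 15 min) | 0.350 M | 0.900 M | 50 °C | all else is in the flask from the start; the feed brings no volume worth counting | 25 min |
| dawn | 0.50 M | 0.350 M (fed, over 15 min) | 0.900 M | 50 °C | all else is in the flask from the start; the feed brings no volume worth counting | 25 min |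
| winter | 0.50 M | 0.350 M (fed, over 15 min) | 0.900 M |  | the addition at 10 °C, then warmed to 50 °C; the feed brings no volume worth counting | 25 min |
| midnight | 0.50 M | 0.350 M | 0.900 M |  | everything together at the start at 10 °C, warmed to 50 °C at 15 min | 25 min |

- ash (time / min: target / %, starting material / %): 1.00: 3.7, 94.0; 3.00: 14.7, 80.6; 5.00: 20.4, 69.7; 8.00: 29.7, 55.6; 12.0: 38.0, 44.7; 15.0: 41.7, 34.3
- cedar (time / min: target / %, starting material / %): 0.200: 0.7, 100.6; 0.333: 0.5, 98.4; 0.500: 3.0, 96.3; 0.833: 2.9, 96.2; 1.50: 5.5, 89.8; 2.50: 8.5, 81.9

(each reading ± 1 percentage point)

- target is meant together with its idle adduct
- what was read earlier has a scatter of 1 percentage point, one standard deviation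
- steps thought possible: starting material -> intermediate; first nucleophile + intermediate <-> target; second nucleophile + intermediate -> other capture product; second nucleophile + target <-> idle adduct
- the earlier runs do not show what temperature does; that part of a forecast is a guess

* the flask that comes out highest in amount of target, in percent of the starting material charged, or "all alike" when all lie within 1.5 percentage points (summer / dawn / winter / midnight / all alike)
* target at the end, in percent of the starting material charged, summer
* target at the end, in percent of the starting material charged, dawn
* target at the end, in percent of the starting material charged, winter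
* target at the end, in percent of the starting material charged, midnight

- The cedar run, with twice the second nucleophile, showed 81.9% left at 2.50 min where this clock gave 83.7%, a gap of 1.8 percentage points on a scatter of 1 point, so I let the fraction of starting material set the order of the rate and treated its turning into intermediate as the rate-limiting step.
- In the ash run the selectivity, the share of the loss reaching target, read 75.8% at 3.00 min, so the target began at about 0.0540 /min of the charge per minute, the clock's rate times that share; by 15.0 min that rate had slowed by two factors, the leftover itself and a share read as 56.3% between 8.00 min and 15.0 min.
- Carried to 25 min, the clock left 30.1% in summer, where the feed ran for 15 min, and 16.8% in dawn; for winter and midnight, guessing that the cold counted for nothing, it left 49.0%.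
- Multiplying the turned fraction by the ash run's overall share at a like turnover, I committed to 44.4% of target in summer and 34.1% in winter and midnight; I carried no share to dawn, whose first nucleophile arrived by feed.
- The forecast chose summer, with 44% there, 35% in dawn, 35% in winter and 35% in midnight, its own grounds being “so that step is rate-limiting and the intermediate stays low”; its winter and midnight figures stood above my 34.1%.
- Summer came out highest at 42.5%, with dawn at 36.3%, winter at 33.8% and midnight at 33.9%, and the starting material stood at 29.8% in summer against the clock's 30.1%, and at 16.5% in dawn against its 16.8%. In summer at 25.0 min the intermediate had a half-life of 0.44 min by the forward step to target alone, far shorter than the clock's 9.72 min for the starting material, and the intermediate stood at 1.48%.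

    starting material → intermediate (k = 0.00120 /s, Ea = 95.0 kJ/mol)
    first nucleophile + intermediate ⇌ target (K = 30.0 /M, k = 0.190 /M/s, Ea = 42.0 kJ/mol, ΔH = −17.0 kJ/mol)
    second nucleophile + intermediate → other capture product (k = 0.0260 /M/s, Ea = 68.0 kJ/mol)
    second nucleophile + target ⇌ idle adduct, settled at all times (K = 17.0 /M, ΔH = −16.0 kJ/mol)
    (constants at 50 °C)

(The runs are calculated with made-up constants, noise included.)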